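Numbering (lignan style): the oxolane arm with the R carbinol is C7–C8–C9 and the arm with the S carbinol is C7'–C8'–C9'. The target is (7R,8R,7'S,8'R) and both arenes are guaiacyl.
Feature: ring carbon C9 is a CH2 held only by the oxolane oxygen and C8 (the oxidation level of formaldehyde), and the exocyclic neighbour of C8 is the benzylic carbinol C7. A C7=C8 styrene therefore maps onto the target by adding O=CH2 at C8 and water at C7.
Cuts: protecting groups first, then O–C9, C9–C8 and C7–O together in one oxonium–Prins step, then C7'–C8' (syn aldol), then C7=C8 (Wittig).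
Forward: vanillin pivalate is used twice, as Wittig partner (C7 arene, chain C7–C8–C8'–C9') and as aldol acceptor (C7' arene). The open chain is complete before the only new ring, the oxolane, closes in step 7.
Stereochemistry: C7' and C8' come from (S)-4-benzyloxazolidin-2-one (Evans syn aldol). C8 is set trans to C8' in the ring closure, and C7 by the face on which water meets the benzylic cation.
Aryl pivalates, rather than silyl or alkyl ethers, keep both benzylic C–O bonds and both arenes inert to the acid of step 7.

Key step: step 7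

Abbreviations: ArP = 3-methoxy-4-(pivaloyloxy)phenyl; TIPS = triisopropylsilyl.
Remark on the chemistry: the two arenes are identical, so the target has two constitutionally alike CH2–CH–CH(OH)Ar arms that differ only in relative configuration. The arm with like descriptors (7R,8R) is assigned to the cyclisation because that relationship is expected from hydration of the conformationally relaxed cation, and the unlike arm (7'S,8'R) is the syn-aldol pattern.

Step 1
Reactants: 1 vanillin
Product: 2 4-formyl-2-methoxyphenyl pivalate (ArP–CHO)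
Conditions: PivCl, Et3N, DMAP (cat.), CH2Cl2, 0 °C → rt
Reagents that add atoms: pivaloyl chloride, CC(C)(C)C(=O)Cl
Why: O-acylation of a phenol with an acid chloride under DMAP catalysis is routine, and the hindered ester lowers the donor strength of the arene to about that of phenyl while standing up to steps 2 to 8.

Step 2
Reactants: 2 4-formyl-2-methoxyphenyl pivalate; 3 (2-carboxyethyl)triphenylphosphonium bromide
Product: 5 (E)-4-ArP-but-3-enoic acid, via ylide 4 (not isolated)
Conditions: 3, NaN(SiMe3)2 (2 equiv per 3), THF, 0 °C; then 2, −20 °C → rt; then 1 M HCl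
Reagents that add atoms: sodium bis(trimethylsilyl)amide, [Na+].C[Si](C)(C)[N-][Si](C)(C)C (its sodium is found in 4 only)
Why: Wittig olefination with the carboxylate-bearing ylide 4 is known to give E-configured 4-arylbut-3-enoic acids from aromatic aldehydes, the aldehyde being far more electrophilic than the hindered aryl ester, and it forms C7=C8 while bringing in C8' and C9'.

Step 3
Reactants: 5 (E)-4-ArP-but-3-enoic acid; 6 (S)-4-benzyloxazolidin-2-one
Product: 8 (S)-4-benzyl-3-[(E)-4-ArP-but-3-enoyl]oxazolidin-2-one, via mixed pivalic anhydride 7 (not isolated)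
Conditions: PivCl, Et3N, THF, −20 °C; then LiCl, 6, −20 °C → rt
Reagents that add atoms: pivaloyl chloride, CC(C)(C)C(=O)Cl (its acyl group is found in 7 only)
Why: N-acylation of the oxazolidinone through a mixed pivalic anhydride with LiCl and Et3N needs no strong base, attack goes to the less hindered carbonyl of 7, and the double bond stays in conjugation with the arene.

Step 4
Reactants: 8 (S)-4-benzyl-3-[(E)-4-ArP-but-3-enoyl]oxazolidin-2-one; 2 4-formyl-2-methoxyphenyl pivalate
Product: 11 (4S)-4-benzyl-3-{(2S,3E)-2-[(S)-ArP(hydroxy)methyl]-4-ArP-but-3-enoyl}oxazolidin-2-one, via dibutylboron dienolate 9 (not isolated), via boron aldolate 10 (not isolated)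
Conditions: Bu2BOTf, Et3N, CH2Cl2, −78 → 0 °C; then 2, −78 → 0 °C; then pH 7 buffer, MeOH, 30% H2O2, 0 °C
Reagents that add atoms: dibutylboron triflate, CCCCB(CCCC)OS(=O)(=O)C(F)(F)F (its Bu2B group is found in 9 and 10 only)
Why: Evans syn aldol addition: soft enolisation gives the Z-configured boron dienolate 9, which reacts at its α-carbon (as the dienolates of crotonyl and butenoyl imides do) through a chair Zimmerman–Traxler transition state on the face turned away from the benzyl group of the auxiliary, and this sets C8' and C7' together (2S and carbinol S in 11, the sense known for the S-auxiliary and aromatic aldehydes).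

Step 5
Reactants: 11 the syn aldol
Product: 12 (4S)-4-benzyl-3-{(2S,3E)-2-[(S)-ArP(triisopropylsilyloxy)methyl]-4-ArP-but-3-enoyl}oxazolidin-2-one
Conditions: TIPSOTf, 2,6-lutidine, CH2Cl2, 0 °C → rt
Reagents that add atoms: triisopropylsilyl triflate, CC(C)[Si](C(C)C)(C(C)C)OS(=O)(=O)C(F)(F)F
Why: Silylation with a silyl triflate and 2,6-lutidine caps hindered aldol carbinols without retro-aldol cleavage or epimerisation, and TIPS is taken for its stability to the acid of step 7 and for the bulk it places beside C8'.

Step 6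
Reactants: 12 the silylated imide
Product: 13 (2R,3E)-2-[(S)-ArP(triisopropylsilyloxy)methyl]-4-ArP-but-3-en-1-ol
Conditions: LiBH4, MeOH (1 equiv), THF, 0 °C
Reagents that add atoms: none
Why: Reductive cleavage of an N-acyloxazolidinone with LiBH4 and MeOH takes place at the activated acyl carbonyl at 0 °C, where the hindered aryl pivalates, the styrene and the configuration at C8' (now R only through a change of CIP ranking) should be left as they are, and the auxiliary is recovered.

Step 7
Reactants: 13 (2R,3E)-2-[(S)-ArP(triisopropylsilyloxy)methyl]-4-ArP-but-3-en-1-ol; 14 formaldehyde (charged as paraformaldehyde)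
Product: 18 (3R,4R)-3-[(R)-ArP(hydroxy)methyl]-4-[(S)-ArP(triisopropylsilyloxy)methyl]oxolane, via hemiformal 15 (not isolated), via oxocarbenium ion 16 (not isolated), via benzylic cation 17 (not isolated)
Conditions: (CH2O)n, TfOH (20 mol %), H2O (3 equiv), CH2Cl2–MeNO2, 0 °C → rt
Reagents that add atoms: water, O
Why: The primary alcohol and formaldehyde give hemiformal 15, TfOH ionises it to the O-alkyl oxocarbenium ion 16 (O–C9), the nearer styrene carbon C8 attacks its CH2 carbon (C9–C8) and water adds to the benzylic cation 17 (C7–O); the closest known reaction type is the oxonium–Prins cyclisation of styrenyl homoallylic alcohols with aldehydes, here with hydroxy termination as in Prins routes to 4-hydroxytetrahydropyrans. The oxolane closes 5-exo-trig with respect to the styrene (endo with respect to C=O+), and this mode should win over 6-endo closure and over a 2-oxonia-Cope shift because only attack through C8 leaves the charge on a benzylic carbon and neither alternative keeps the arene in conjugation. C8 is set trans to C8' because in the envelope transition state the bulky CH(OTIPS)ArP group on C8' lies pseudo-equatorial and turns away from C7. C7 is set after the ring has closed: the E-alkene delivers 17 with H8 already eclipsing the arene (least 1,3-allylic strain), one face of the cation then looks towards the C9 methylene group and the other towards C8' and its silyloxybenzyl arm, so water should enter from the C9 side, anti to the C8–C8' bond in the Felkin-type manner known for chiral secondary benzylic cations, which places 7R beside 8R. The step needs five- over six-ring closure, trans C8/C8', the C9-side face at C7 and capture by water ahead of Friedel–Crafts closure onto the other arene, and these rest on benzylic charge stabilisation, the size of the C8' substituent (twice) and the deliberate excess of water. The pivalates hold both arenes near the donor level of phenyl, so that 18 and the C7'–O bond should not re-ionise under the acid (the kinetic result at C7 and the aldol centre are kept) and ring hydroxymethylation or aryltetralin formation is held back.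

Step 8
Reactants: 18 the silylated oxolane
Product: 19 (3R,4R)-3-[(R)-ArP(hydroxy)methyl]-4-[(S)-ArP(hydroxy)methyl]oxolane
Conditions: HF·pyridine, pyridine, THF, 0 °C → rt
Reagents that add atoms: none
Why: Cleavage of the silyl ether by HF·pyridine is a standard desilylation under weakly acidic conditions in which the aryl esters neither migrate nor cleave and the two benzylic alcohols, still on acylated arenes, do not ionise.

Step 9
Reactants: 19 the diol bis-pivalate
Product: 20 the target (3R,4R)-3-[(R)-hydroxy(4-hydroxy-3-methoxyphenyl)methyl]-4-[(S)-hydroxy(4-hydroxy-3-methoxyphenyl)methyl]oxolane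
Conditions: K2CO3 (3 equiv), MeOH, 0 °C → rt
Reagents that add atoms: none
Why: Carbonate-mediated methanolysis (transesterification) cleaves activated aryl esters at room temperature, well below the conditions under which p-hydroxybenzylic alcohols lose hydroxide to quinone methides, so that the four stereocentres are kept.

Compound list
1 | vanillin | COc1cc(C=O)ccc1O | starting material
2 | 4-formyl-2-methoxyphenyl pivalate | COc1cc(C=O)ccc1OC(=O)C(C)(C)C | intermediate
3 | (2-carboxyethyl)triphenylphosphonium bromide | OC(=O)CC[P+](c1ccccc1)(c1ccccc1)c1ccccc1.[Br-] | starting material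
4 | sodium 3-(triphenylphosphoranylidene)propanoate (ylide) | [Na+].[O-]C(=O)CC=P(c1ccccc1)(c1ccccc1)c1ccccc1 | intermediate
5 | (E)-4-[3-methoxy-4-(pivaloyloxy)phenyl]but-3-enoic acid | COc1cc(/C=C/CC(=O)O)ccc1OC(=O)C(C)(C)C | intermediate
6 | (S)-4-benzyloxazolidin-2-one | O=C1N[C@@H](Cc2ccccc2)CO1 | starting material
7 | mixed anhydride of 5 and pivalic acid | COc1cc(/C=C/CC(=O)OC(=O)C(C)(C)C)ccc1OC(=O)C(C)(C)C | intermediate
8 | (S)-4-benzyl-3-[(E)-4-ArP-but-3-enoyl]oxazolidin-2-one | COc1cc(/C=C/CC(=O)N2[C@@H](Cc3ccccc3)COC2=O)ccc1OC(=O)C(C)(C)C | intermediate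
9 | Z-configured dibutylboron dienolate of 8 | COc1cc(/C=C/C=C(\OB(CCCC)CCCC)N2[C@@H](Cc3ccccc3)COC2=O)ccc1OC(=O)C(C)(C)C | intermediate
10 | dibutylboron aldolate of 11 | COc1cc([C@@H](OB(CCCC)CCCC)[C@H](/C=C/c2ccc(OC(=O)C(C)(C)C)c(OC)c2)C(=O)N2[C@@H](Cc3ccccc3)COC2=O)ccc1OC(=O)C(C)(C)C | intermediate
11 | (4S)-4-benzyl-3-{(2S,3E)-2-[(S)-ArP(hydroxy)methyl]-4-ArP-but-3-enoyl}oxazolidin-2-one | COc1cc([C@@H](O)[C@H](/C=C/c2ccc(OC(=O)C(C)(C)C)c(OC)c2)C(=O)N2[C@@H](Cc3ccccc3)COC2=O)ccc1OC(=O)C(C)(C)C | intermediate
12 | TIPS ether of 11 | COc1cc([C@@H](O[Si](C(C)C)(C(C)C)C(C)C)[C@H](/C=C/c2ccc(OC(=O)C(C)(C)C)c(OC)c2)C(=O)N2[C@@H](Cc3ccccc3)COC2=O)ccc1OC(=O)C(C)(C)C | intermediate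
13 | (2R,3E)-2-[(S)-ArP(triisopropylsilyloxy)methyl]-4-ArP-but-3-en-1-ol | COc1cc([C@@H](O[Si](C(C)C)(C(C)C)C(C)C)[C@H](/C=C/c2ccc(OC(=O)C(C)(C)C)c(OC)c2)CO)ccc1OC(=O)C(C)(C)C | intermediate
14 | formaldehyde (used as paraformaldehyde) | C=O | starting material
15 | hemiformal (O-hydroxymethyl ether) of 13 | COc1cc([C@@H](O[Si](C(C)C)(C(C)C)C(C)C)[C@H](/C=C/c2ccc(OC(=O)C(C)(C)C)c(OC)c2)COCO)ccc1OC(=O)C(C)(C)C | intermediate
16 | O-alkyl oxocarbenium ion from 15 | COc1cc([C@@H](O[Si](C(C)C)(C(C)C)C(C)C)[C@H](/C=C/c2ccc(OC(=O)C(C)(C)C)c(OC)c2)C[O+]=C)ccc1OC(=O)C(C)(C)C | intermediate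
17 | oxolan-3-yl benzylic cation (charge on C7; 8R,8'R,7'S) | COc1cc([C@@H](O[Si](C(C)C)(C(C)C)C(C)C)[C@H]2COC[C@@H]2[CH+]c2ccc(OC(=O)C(C)(C)C)c(OC)c2)ccc1OC(=O)C(C)(C)C | intermediate
18 | (3R,4R)-3-[(R)-ArP(hydroxy)methyl]-4-[(S)-ArP(triisopropylsilyloxy)methyl]oxolane | COc1cc([C@@H](O[Si](C(C)C)(C(C)C)C(C)C)[C@H]2COC[C@@H]2[C@@H](O)c2ccc(OC(=O)C(C)(C)C)c(OC)c2)ccc1OC(=O)C(C)(C)C | intermediate
19 | (3R,4R)-3-[(R)-ArP(hydroxy)methyl]-4-[(S)-ArP(hydroxy)methyl]oxolane | COc1cc([C@@H](O)[C@H]2COC[C@@H]2[C@@H](O)c2ccc(OC(=O)C(C)(C)C)c(OC)c2)ccc1OC(=O)C(C)(C)C | intermediate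
20 | CNP0157038.2, (7R,8R,7'S,8'R) in the numbering used here | COc1cc([C@@H](O)[C@H]2COC[C@@H]2[C@@H](O)c2ccc(O)c(OC)c2)ccc1O | target

Total step count: 9. Longest linear sequence: 9 steps (1 → 2 → 5 → 8 → 11 → 12 → 13 → 18 → 19 → 20); compound 2 enters a second time in step 4.

Steps most likely to fail

Step 7: the facial selectivity in the capture of the benzylic cation by water may be poor or inverted; the ring closure itself is less in doubt. The fallback sets out from 13 and comes back at 20, and it sets C7 by hydride delivery and SN2 inversion instead of cation capture. Compound 13 is cyclised as in step 7 and the C7 epimers are not separated. The mixture of 18 and the 7S alcohol F1 is oxidised with Dess–Martin periodinane in CH2Cl2 to the aryl ketone F2. Zn(BH4)2 in Et2O at −20 °C, held between the ketone oxygen and the oxolane oxygen, should deliver hydride to the face away from C8' and return the 7S alcohol F1 alone. A Mitsunobu reaction (4-nitrobenzoic acid, PPh3, DIAD, toluene) inverts C7, cleanly because the acylated arene does not support ionisation, and gives the 7R 4-nitrobenzoate F3. HF·pyridine frees O7' to give the hydroxy ester F4. K2CO3 in MeOH then cleaves the nitrobenzoate together with both pivalates to give 20.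

Step 4: the double bond may shift into conjugation with the imide during enolisation, the aryl-substituted dienolate may react through its γ-carbon, or the syn selectivity may erode. The fallback sets out from 6 and 2 and comes back at 13, and it brings in the C7 arene only after the aldol step. Compound 6 is N-acylated (n-BuLi, (E)-crotonyl chloride, THF, −78 °C) to the crotonyl imide F5. Its Bu2BOTf/Et3N dienolate is the standard case of α-selective syn aldol addition and should give with 2 the α-vinyl aldol F6. TIPSOTf and 2,6-lutidine give the silyl ether F7, and LiBH4/MeOH gives the vinyl alcohol F8. A Heck arylation of the terminal vinyl group with 4-iodo-2-methoxyphenyl pivalate F9 (from commercial 4-iodo-2-methoxyphenol and pivaloyl chloride) under Pd(OAc)2, Bu4NCl, NaHCO3, DMF, 60 °C forms the E-styrene and gives 13.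

Step 6: hydride may attack the ring carbonyl of the auxiliary because the acyl carbonyl is screened by the TIPS ether and the styryl group, and aryl pivalate may be lost on long exposure to LiBH4. The fallback sets out from 11 and comes back at 13, and it removes the auxiliary before silylation. With the β-hydroxyl free the acyl carbonyl is open, so NaBH4 in THF–H2O, which spares aryl pivalates, should suffice and give the diol F10. Excess TIPSOTf and 2,6-lutidine give the bis-silyl ether F11. Camphorsulfonic acid in MeOH–CH2Cl2 at 0 °C removes the unhindered primary TIPS group selectively and gives 13.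

Further compounds
F1 | step 7 | (3R,4R)-3-[(S)-ArP(hydroxy)methyl]-4-[(S)-ArP(triisopropylsilyloxy)methyl]oxolane (7S epimer of 18) | COc1cc([C@@H](O[Si](C(C)C)(C(C)C)C(C)C)[C@H]2COC[C@@H]2[C@H](O)c2ccc(OC(=O)C(C)(C)C)c(OC)c2)ccc1OC(=O)C(C)(C)C
F2 | step 7 | ArP {(3R,4R)-4-[(S)-ArP(triisopropylsilyloxy)methyl]oxolan-3-yl} ketone | COc1cc([C@@H](O[Si](C(C)C)(C(C)C)C(C)C)[C@H]2COC[C@@H]2C(=O)c2ccc(OC(=O)C(C)(C)C)c(OC)c2)ccc1OC(=O)C(C)(C)C
F3 | step 7 | 7R 4-nitrobenzoate of 18 | COc1cc([C@@H](O[Si](C(C)C)(C(C)C)C(C)C)[C@H]2COC[C@@H]2[C@@H](OC(=O)c2ccc(cc2)[N+](=O)[O-])c2ccc(OC(=O)C(C)(C)C)c(OC)c2)ccc1OC(=O)C(C)(C)C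
F4 | step 7 | 7R 4-nitrobenzoate of 19 (O7' free) | COc1cc([C@@H](O)[C@H]2COC[C@@H]2[C@@H](OC(=O)c2ccc(cc2)[N+](=O)[O-])c2ccc(OC(=O)C(C)(C)C)c(OC)c2)ccc1OC(=O)C(C)(C)C
F5 | step 4 | (S)-4-benzyl-3-[(E)-but-2-enoyl]oxazolidin-2-one | C/C=C/C(=O)N1[C@@H](Cc2ccccc2)COC1=O
F6 | step 4 | (4S)-4-benzyl-3-{(2S)-2-[(S)-ArP(hydroxy)methyl]but-3-enoyl}oxazolidin-2-one | COc1cc([C@@H](O)[C@H](C=C)C(=O)N2[C@@H](Cc3ccccc3)COC2=O)ccc1OC(=O)C(C)(C)C
F7 | step 4 | TIPS ether of F6 | COc1cc([C@@H](O[Si](C(C)C)(C(C)C)C(C)C)[C@H](C=C)C(=O)N2[C@@H](Cc3ccccc3)COC2=O)ccc1OC(=O)C(C)(C)C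
F8 | step 4 | (2R)-2-[(S)-ArP(triisopropylsilyloxy)methyl]but-3-en-1-ol | COc1cc([C@@H](O[Si](C(C)C)(C(C)C)C(C)C)[C@H](C=C)CO)ccc1OC(=O)C(C)(C)C
F9 | step 4 | 4-iodo-2-methoxyphenyl pivalate | COc1cc(I)ccc1OC(=O)C(C)(C)C
F10 | step 6 | (2R,3E)-2-[(S)-ArP(hydroxy)methyl]-4-ArP-but-3-en-1-ol | COc1cc([C@@H](O)[C@H](/C=C/c2ccc(OC(=O)C(C)(C)C)c(OC)c2)CO)ccc1OC(=O)C(C)(C)C
F11 | step 6 | bis-TIPS ether of F10 | COc1cc([C@@H](O[Si](C(C)C)(C(C)C)C(C)C)[C@H](/C=C/c2ccc(OC(=O)C(C)(C)C)c(OC)c2)CO[Si](C(C)C)(C(C)C)C(C)C)ccc1OC(=O)C(C)(C)C
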